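**Retrosynthetic overview**

- Feature: the hexasubstituted ring is a phloroglucinol, the enol form of a cyclohexane-1,3,5-trione. C2, C4 and C6 (O-bearing) are carbonyl-derived; C1 (benzoyl-bearing), C3 and C5 (prenyl-bearing) are enolate-type carbons. The ring is therefore a folded benzoyl tetraketide.
- Key disconnection: ring bonds C4–C5 and C1–C2. C1/C6/C5, with the benzoyl group and the C5 prenyl chain, come from a 1,3-bis(trimethylsilyloxy)diene. C2/C3/C4, with the C3 prenyl group, come from prenylmalonyl dichloride ([3+3]: C-acylation, then Claisen-type closure).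
- Diene: double O-silylation of 7-methyl-1-phenyloct-6-ene-1,3-dione, made by γ-prenylation of the benzoylacetone dianion.
- Dichloride: diethyl malonate, C-prenylation, saponification, chlorination.
- Ring order: the phenyl ring is bought; the phloroglucinol ring is the only ring made and is closed last, already carrying all six substituents.

Key step: step 6

Remark: the target has no stereocentre and is achiral, so no stereocontrol is required. The enol ether geometries drawn for 3, 5, 6 and 13 are the expected ones, and any E/Z mixture serves equally because these carbons end as ring or carbonyl carbons.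

**Route**

Step 1
Reactants: 1 1-phenylbutane-1,3-dione (benzoylacetone); 2 1-bromo-3-methylbut-2-ene (prenyl bromide)
Product: 4 7-methyl-1-phenyloct-6-ene-1,3-dione, via dilithium dianion 3 (not isolated)
Conditions: LDA (2.1 equiv), THF, 0 °C; 2 (1.0 equiv), −78 → 0 °C; cold 1 M HCl to pH 4
Reagents that add atoms: none
Why: Two equivalents of LDA give dianion 3, whose terminal carbanion is far more nucleophilic than the stabilised central carbon and displaces bromide from the primary allylic carbon by SN2 (Hauser-type γ-alkylation of a β-diketone dianion), leaving the unreactive monoanion of 4.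

Step 2
Reactants: 4 7-methyl-1-phenyloct-6-ene-1,3-dione
Product: 6 (1Z,3Z)-7-methyl-1-phenyl-1,3-bis(trimethylsilyloxy)octa-1,3,6-triene, via mono silyl enol ether 5 (not isolated)
Conditions: TMSOTf (2.2 equiv), Et3N (3 equiv), Et2O, 0 °C → rt; ammonium triflate layer separated, solvent removed under argon; used at once
Reagents that add atoms: trimethylsilyl trifluoromethanesulfonate, C[Si](C)(C)OS(=O)(=O)C(F)(F)F
Why: Soft enolisation and O-silylation with a silyl triflate and a tertiary amine (Simchen-type preparation of 1,3-bis(silyloxy)-1,3-dienes from 1,3-diketones) should silylate the chelated enol first to 5 (its 3-silyloxy regioisomer converges on the same diene) and then enolise the remaining carbonyl toward C4, the only side with hydrogens, while the isolated C6=C7 alkene is untouched.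

Step 3
Reactants: 7 diethyl malonate; 2 1-bromo-3-methylbut-2-ene (prenyl bromide)
Product: 9 diethyl 2-(3-methylbut-2-en-1-yl)malonate, via sodium enolate 8 (not isolated)
Conditions: NaOEt (1.0 equiv), 7 (1.5 equiv), EtOH, 0 °C; 2 (1.0 equiv), 0 °C → rt; distillation
Reagents that add atoms: none
Why: Malonic ester alkylation, an SN2 reaction of the soft enolate 8 at the primary carbon of the allylic bromide, with the excess of malonate suppressing dialkylation.

Step 4
Reactants: 9 diethyl 2-(3-methylbut-2-en-1-yl)malonate
Product: 11 2-(3-methylbut-2-en-1-yl)malonic acid, via dipotassium salt 10 (not isolated)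
Conditions: KOH (2.5 equiv), EtOH/H2O, rt → 40 °C; 1 M HCl to pH 2 at 0 °C, Et2O extraction, no heating
Reagents that add atoms: potassium hydroxide, [K+].[OH-]
Why: Saponification (BAc2) of both esters to dicarboxylate 10 and protonation in the cold, where the malonic acid should not decarboxylate and the trisubstituted alkene is neither hydrated nor lactonised.

Step 5
Reactants: 11 2-(3-methylbut-2-en-1-yl)malonic acid
Product: 12 2-(3-methylbut-2-en-1-yl)malonyl dichloride
Conditions: (COCl)2 (2.4 equiv), DMF (cat.), CH2Cl2, 0 °C → rt; volatiles removed below 25 °C, short-path distillation in high vacuum; used at once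
Reagents that add atoms: oxalyl chloride, O=C(Cl)C(=O)Cl
Why: Acid chloride formation through the Vilsmeier-type chloroiminium species at or below room temperature, conditions under which γ,δ-unsaturated prenyl-type acids are routinely chlorinated without hydrochlorination of the alkene and under which loss of HCl to the chlorocarbonyl ketene is slow.

Step 6
Reactants: 6 (1Z,3Z)-7-methyl-1-phenyl-1,3-bis(trimethylsilyloxy)octa-1,3,6-triene; 12 2-(3-methylbut-2-en-1-yl)malonyl dichloride
Product: 14 clusiaphenone B, via acyclic acid chloride 13 (not isolated)
Conditions: 12 (1.1 equiv), TMSOTf (0.3 equiv), 2,6-di-tert-butyl-4-methylpyridine (0.3 equiv), CH2Cl2 (0.02 M), −78 °C, slow addition of 6; −78 → −20 °C; MeOH, then cold pH 5 citrate buffer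
Reagents that add atoms: none
Why: Proposed new method: TMSOTf activates one acyl chloride group of 12, and the terminal diene carbon of 6 (future ring C5, the most nucleophilic site) attacks it in a vinylogous Mukaiyama-type acylation with loss of Me3SiCl, forming ring bond C4–C5 and giving 13; the remaining silyl enol ether carbon (future C1) then attacks the second activated acyl chloride, forming C1–C2 with loss of a second Me3SiCl, and the triketo tautomer so formed aromatises to 14 by enolisation. The closest known reaction types are the TMSOTf-catalysed cyclisations of 1,3-bis(silyl enol ethers) with oxalyl chloride and other dielectrophiles, the terminal C-acylation of such dienes by acid chlorides, and the base-mediated Claisen cyclisation of 3,5,7-triketo esters to acylphloroglucinols. The one ring is closed in the 6-(enolexo)-exo-trig mode, the enol ether double bond C1=C(OSiMe3)Ph lying outside the new ring. No stereocentre is created, and the two transient sp3 centres of 13 become aromatic carbons. The selectivity needed is C-acylation at C1 over lactonisation through the C6 enol oxygen and over intermolecular acylation: C1 is already a silyl enol ether, whereas the oxygen nucleophile would first require enolisation of the α-prenylated C4/C6 diketone of 13, which is slow at −78 °C in the buffered, amine-free medium; slow addition at high dilution keeps the closure intramolecular, and the prenyl group on C3 excludes the aldol fold because C3 would become quaternary. The hindered pyridine takes up adventitious TfOH and HCl without binding the silyl triflate, so that the prenyl groups should be neither hydrochlorinated nor cyclised onto the flanking phenols, and the methanol and buffer treatment hydrolyses any aryl silyl ether.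

**Compound list**

1 | 1-phenylbutane-1,3-dione (benzoylacetone) | CC(=O)CC(=O)c1ccccc1 | starting material
2 | 1-bromo-3-methylbut-2-ene (prenyl bromide) | CC(C)=CCBr | starting material
3 | dilithium (Z)-1-phenylbuta-1,3-diene-1,3-diolate (dianion of 1) | C=C(O[Li])/C=C(\O[Li])c1ccccc1 | intermediate
4 | 7-methyl-1-phenyloct-6-ene-1,3-dione | CC(C)=CCCC(=O)CC(=O)c1ccccc1 | intermediate
5 | (Z)-7-methyl-1-phenyl-1-(trimethylsilyloxy)octa-1,6-dien-3-one | C[Si](C)(C)O/C(c1ccccc1)=C\C(=O)CCC=C(C)C | intermediate
6 | (1Z,3Z)-7-methyl-1-phenyl-1,3-bis(trimethylsilyloxy)octa-1,3,6-triene | C[Si](C)(C)O/C(c1ccccc1)=C\C(O[Si](C)(C)C)=C\CC=C(C)C | intermediate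
7 | diethyl malonate | CCOC(=O)CC(=O)OCC | starting material
8 | sodium enolate of diethyl malonate | [Na+].CCOC(=O)[CH-]C(=O)OCC | intermediate
9 | diethyl 2-(3-methylbut-2-en-1-yl)malonate | CCOC(=O)C(CC=C(C)C)C(=O)OCC | intermediate
10 | dipotassium 2-(3-methylbut-2-en-1-yl)malonate | [K+].[K+].CC(C)=CCC(C(=O)[O-])C(=O)[O-] | intermediate
11 | 2-(3-methylbut-2-en-1-yl)malonic acid | CC(C)=CCC(C(=O)O)C(=O)O | intermediate
12 | 2-(3-methylbut-2-en-1-yl)malonyl dichloride | CC(C)=CCC(C(=O)Cl)C(=O)Cl | intermediate
13 | (Z)-2,4-bis(3-methylbut-2-en-1-yl)-3,5-dioxo-7-phenyl-7-(trimethylsilyloxy)hept-6-enoyl chloride (C2 and C4 unspecified, epimeric mixture) | C[Si](C)(C)O/C(c1ccccc1)=C\C(=O)C(CC=C(C)C)C(=O)C(CC=C(C)C)C(=O)Cl | intermediate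
14 | clusiaphenone B, phenyl[2,4,6-trihydroxy-3,5-bis(3-methylbut-2-en-1-yl)phenyl]methanone | CC(C)=CCc1c(O)c(CC=C(C)C)c(O)c(C(=O)c2ccccc2)c1O | target

**Step count**

Total steps: 6. Longest linear sequence: 4 (steps 3, 4, 5, 6); the diene branch is steps 1, 2, 6.

**Steps most likely to fail**

1. Step 6 (proposed new method). The second acylation may proceed through the C6 enol oxygen (lactonisation) instead of through C1, the acyl chloride may be captured intermolecularly, or acid may cyclise a prenyl group onto a neighbouring phenol. The fallback separates the two bond formations into known reactions and sets out from 9 and 6. Half-saponification of 9 (KOH, 1.0 equiv, EtOH, rt) should give potassium 2-(ethoxycarbonyl)-5-methylhex-4-enoate F1. Oxalyl chloride with catalytic DMF in CH2Cl2 at 0 °C should convert it under neutral conditions into ethyl 2-(chlorocarbonyl)-5-methylhex-4-enoate F2. Terminal C-acylation of diene 6 with F2 (TMSOTf cat., CH2Cl2, −78 → −20 °C) should give ethyl (Z)-2,4-bis(3-methylbut-2-en-1-yl)-3,5-dioxo-7-phenyl-7-(trimethylsilyloxy)hept-6-enoate F3. Aqueous citric acid work-up hydrolyses it to ethyl 2,4-bis(3-methylbut-2-en-1-yl)-3,5,7-trioxo-7-phenylheptanoate F4. Claisen cyclisation of this 3,5,7-triketo ester with NaOEt in EtOH (0 °C → rt, then dilute acid), driven by aromatisation, returns to the route at 14.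

2. Step 5. HCl released during chlorination may add to the trisubstituted alkene, or the monosubstituted malonyl chloride may lose HCl to a ketene and oligomerise on concentration. The fallback sets out from 11 and avoids any free HCl. Silylation with hexamethyldisilazane (cat. Me3SiCl, CH2Cl2, rt) should give bis(trimethylsilyl) 2-(3-methylbut-2-en-1-yl)malonate F5. Oxalyl chloride with catalytic DMF in CH2Cl2 at 0 °C then exchanges each silyl ester for an acid chloride, releasing only Me3SiCl, CO and CO2, and returns to the route at 12.

3. Step 2. The second silylation may stop short, or the diene may be hydrolysed back to 4 during isolation. The fallback sets out from 4 and replaces soft enolisation by a stepwise hard-enolisation sequence. Me3SiCl and Et3N in pentane at rt give the mono silyl enol ether 5, isolated by filtration and evaporation. Kinetic deprotonation with LDA in THF at −78 °C then gives lithium (1Z,3Z)-7-methyl-1-phenyl-1-(trimethylsilyloxy)octa-1,3,6-trien-3-olate F6, which is trapped with Me3SiCl (−78 → 0 °C) and returns to the route at 6.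

**Further compounds**

F1 | step 6 | potassium 2-(ethoxycarbonyl)-5-methylhex-4-enoate (racemic) | [K+].CCOC(=O)C(CC=C(C)C)C(=O)[O-]
F2 | step 6 | ethyl 2-(chlorocarbonyl)-5-methylhex-4-enoate (racemic) | CCOC(=O)C(CC=C(C)C)C(=O)Cl
F3 | step 6 | ethyl (Z)-2,4-bis(3-methylbut-2-en-1-yl)-3,5-dioxo-7-phenyl-7-(trimethylsilyloxy)hept-6-enoate (C2 and C4 unspecified, epimeric mixture) | CCOC(=O)C(CC=C(C)C)C(=O)C(CC=C(C)C)C(=O)/C=C(\O[Si](C)(C)C)c1ccccc1
F4 | step 6 | ethyl 2,4-bis(3-methylbut-2-en-1-yl)-3,5,7-trioxo-7-phenylheptanoate (C2 and C4 unspecified, epimeric and tautomeric mixture) | CCOC(=O)C(CC=C(C)C)C(=O)C(CC=C(C)C)C(=O)CC(=O)c1ccccc1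
F5 | step 5 | bis(trimethylsilyl) 2-(3-methylbut-2-en-1-yl)malonate | CC(C)=CCC(C(=O)O[Si](C)(C)C)C(=O)O[Si](C)(C)C
F6 | step 2 | lithium (1Z,3Z)-7-methyl-1-phenyl-1-(trimethylsilyloxy)octa-1,3,6-trien-3-olate | C[Si](C)(C)O/C(c1ccccc1)=C\C(O[Li])=C\CC=C(C)C
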